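Ring A carries oxygen on C1 and on C4, a 1,4-relationship that ordinary carbonyl polarity cannot assemble. The route therefore rests on the C1–C2 disconnection, with C2 acting as the β-carbanion (homoenolate) of a C4 ketone. In one operation diethylzinc opens a 1-hydroxycyclopropyl group on C5 and the C2–zinc species adds to a C1 aldehyde on the quaternary C10. This closes ring A as a trans-decalin and sets the equatorial 1β-carbinol through chelation to O9. The precursor is an all-equatorial ring B cyclohexane, built from (S)-carvone, that holds both reacting arms trans-diequatorial. The C4 ketone later becomes the 4,15-diol which, together with O6, takes up the orthocinnamate.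

Key step: step 14

Assumption: eudesmane numbering (C1–C15) is kept for all intermediates; β is the face of ring B that bears the C14 methyl group on C10 and α the opposite face; aldehyde 22 is drawn open although it may rest partly as its lactol with O4.

Step 1
Reactants: 1 (S)-(+)-carvone; 2 vinylmagnesium bromide
Product: 3 2-methyl-5-isopropenyl-3-vinylcyclohexanone (vinyl on C5 β; isopropenyl on C7 α; both C10 epimers)
Conditions: 2 (1.5 equiv), CuBr·SMe2 (10 mol %), THF, −78 → −20 °C
Reagents that add atoms: vinylmagnesium bromide, C=C[Mg]Br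
Why: Copper-catalysed 1,4-addition of a Grignard reagent to a cyclohexenone, in which axial attack on the half-chair with the C7 isopropenyl group equatorial brings the vinyl group (the future C4) to the face opposite that group and so fixes C5, while the C10 epimer mixture is of no consequence.

Step 2
Reactants: 3 vinyl ketone
Product: 4 3-isopropyl-6-methyl-5-vinylcyclohex-2-enone (vinyl on C5 β; both C10 epimers)
Conditions: p-TsOH·H2O (20 mol %), benzene, reflux
Reagents that add atoms: none
Why: Acid-catalysed alkene isomerisation of the dihydrocarvone-to-carvenone type, in which protonation of the 1,1-disubstituted alkene gives the tertiary C11 cation and proton loss plus enol-mediated migration end in the conjugated C7=C8 enone as the thermodynamic sink; the monosubstituted vinyl group is too weakly basic to react, and the C7 stereocentre, its relay task done, is erased on purpose.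

Step 3
Reactants: 4 enone; 5 formaldehyde (monomer from cracked paraformaldehyde)
Product: 7 6-(hydroxymethyl)-3-isopropyl-6-methyl-5-vinylcyclohex-2-enone (C1 hydroxymethyl α on C10; C14 methyl β; vinyl β on C5), via lithium dienolate 6 (not isolated)
Conditions: LiN(iPr)2, THF, −78 → −30 °C; HCHO (g), −78 °C
Reagents that add atoms: formaldehyde, C=O
Why: Kinetic α'-deprotonation of the enone followed by aldol addition to formaldehyde, in which allylic strain against the C10 methyl group holds the C5 vinyl group pseudoaxial so that the electrophile enters from the opposite α face and the quaternary C10 forms with C1 trans to C4.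

Step 4
Reactants: 7 hydroxymethyl enone
Product: 10 trans-fused bicyclic lactol (C1–O–C4 bridge; hemiacetal carbon C4; enone C7=C8–C9=O kept), via secondary ozonide 8 (not isolated), via hydroxy aldehyde 9 (not isolated)
Conditions: O3, CH2Cl2, Sudan Red 7B, −78 °C; Me2S, −78 °C → rt
Reagents that add atoms: ozone, [O-][O+]=O
Why: Ozonolysis with reductive work-up, in which the monosubstituted alkene is consumed well before the electron-poor trisubstituted enone (dye end-point) and the C4 aldehyde is captured at once by the neighbouring C1 hydroxyl group as a five-membered lactol.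

Step 5
Reactants: 10 lactol
Product: 11 trans-fused γ-lactone enone (C1H2–O–C4(=O) lactone on C10 and C5; H5 α; C14 β)
Conditions: nPr4N[RuO4] (5 mol %), N-methylmorpholine N-oxide, 4 Å MS, CH2Cl2, rt
Reagents that add atoms: none
Why: Ley–Griffith oxidation of a lactol to the γ-lactone, which masks the C1 alcohol and the C4 carboxyl carbon in a single group and, being trans-fused, locks ring B in the conformation with C14 axial that steers all later additions.

Step 6
Reactants: 11 lactone enone
Product: 12 tert-butyldimethylsilyl dienol ether (C9(OTBS)=C8–C7(iPr)=C6 homoannular diene; lactone unchanged)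
Conditions: TBSOTf, Et3N, CH2Cl2, 0 °C
Reagents that add atoms: tert-butyldimethylsilyl triflate, CC(C)(C)[Si](C)(C)OS(=O)(=O)C(F)(F)F
Why: Soft enolisation with a silyl triflate and an amine, in which the quaternary C10 leaves only γ-deprotonation and the amine takes the axial ring hydrogen on C6 rather than the isopropyl methine hydrogen, whose alignment with the π system would cost allylic strain.

Step 7
Reactants: 12 silyl dienol ether
Product: 14 6α-hydroxy enone lactone (OH on C6 α; C7=C8–C9=O), via endoperoxide 13 (not isolated)
Conditions: O2, tetraphenylporphyrin (cat.), visible light, CH2Cl2, −78 °C; thiourea, MeOH, −78 °C → rt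
Reagents that add atoms: dioxygen, O=O
Why: [4+2] photooxygenation of a cisoid 1-oxygenated cyclohexa-1,3-diene (ascaridole type) followed by thiourea reduction of the O–O bond, in which singlet oxygen bridges C6 and C9 on the α face away from the pseudoaxial C14 methyl group and the C9 silyl hemiketal then collapses to the enone, leaving the 6α-hydroxyl group.

Step 8
Reactants: 14 6α-hydroxy enone lactone
Product: 15 6α-hydroxy-7β-isopropyl-9-keto lactone (H7 α; isopropyl equatorial)
Conditions: H2 (1 atm), [Ir(cod)(PCy3)(py)]PF6 (5 mol %), CH2Cl2, rt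
Reagents that add atoms: none
Why: Hydroxyl-directed homogeneous hydrogenation, in which the cationic iridium complex binds the 6α-hydroxyl group and delivers hydrogen to the same, also less hindered, α face of C7=C8 so that the isopropyl group on C7 becomes β and equatorial.

Step 9
Reactants: 15 hydroxy keto lactone
Product: 16 6α-benzyloxy-9-keto lactone
Conditions: BnOC(=NH)CCl3, TfOH (cat.), CH2Cl2/cyclohexane, 0 °C → rt
Reagents that add atoms: benzyl 2,2,2-trichloroacetimidate, N=C(OCc1ccccc1)C(Cl)(Cl)Cl
Why: Acid-catalysed O-benzylation with a trichloroacetimidate avoids an alkoxide and hence retro-aldol opening or epimerisation of the β-hydroxy lactone, and benzyl is chosen for O6 because hydrogenolysis can later remove it without touching the silicon-based groups on O1 and O9.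

Step 10
Reactants: 16 benzyloxy keto lactone
Product: 17 6α-benzyloxy-9β-hydroxy lactone (OH on C9 equatorial)
Conditions: NaBH4, MeOH/CH2Cl2, −20 → 0 °C
Reagents that add atoms: none
Why: Borohydride reduction of a conformationally locked cyclohexanone, in which hydride attacks C9 axially from the α face, anti to the adjacent axial C14 methyl group, to give the equatorial 9β-alcohol while the lactone survives at this temperature.

Step 11
Reactants: 17 9β-alcohol
Product: 18 6α-benzyloxy-9β-[2-(trimethylsilyl)ethoxymethoxy] lactone
Conditions: SEMCl, iPr2NEt, Bu4NI (cat.), CH2Cl2, 40 °C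
Reagents that add atoms: 2-(trimethylsilyl)ethoxymethyl chloride, C[Si](C)(C)CCOCCl
Why: Alkoxymethylation of a hindered alcohol under amine-base conditions, the SEM group offering a Lewis-basic oxygen on C9 for chelation in step 14 and, unlike purely acid-labile acetal groups, leaving with fluoride at the end when the acid-sensitive orthoester is present.

Step 12
Reactants: 18 lactone; 19 ethylmagnesium bromide
Product: 20 diol (1-hydroxycyclopropyl group on C5 β; C1 hydroxymethyl on C10 α; O6 benzyl; O9 SEM)
Conditions: 19 (4 equiv), Ti(OiPr)4 (0.5 equiv), THF, 0 °C → rt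
Reagents that add atoms: ethylmagnesium bromide, CC[Mg]Br
Why: Kulinkovich reaction of a lactone, in which the titanacyclopropane formed from ethylmagnesium bromide acts as a 1,2-dicarbanion on the C4 carbonyl group, delivers C2 and C3 as the cyclopropane methylenes and frees the C1 primary alcohol in the same operation.

Step 13
Reactants: 20 diol
Product: 22 ring B aldehyde (C1 formyl and C14 methyl on C10; 1-hydroxycyclopropyl on C5; O6 benzyl; O9 SEM), via alkoxysulfonium chloride 21 (not isolated)
Conditions: (COCl)2, DMSO, CH2Cl2, −78 °C; Et3N, −78 → −20 °C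
Reagents that add atoms: none
Why: Swern oxidation, in which only the primary alcohol carries a carbinol hydrogen, the tertiary cyclopropanol is inert to this non-metallic, non-radical oxidant at low temperature, and no oxidant remains when the aldehyde is released, so that its lactol form cannot be overoxidised back to the lactone.

Step 14
Reactants: 22 ring B aldehyde
Product: 26 1β-hydroxy-15-nor-eudesman-4-one 6-O-benzyl 9-O-SEM ether (trans-decalin; H5 α; C14 β), via ethylzinc cyclopropoxide 23 (not isolated), via zinc homoenolate 24 (not isolated), via ethylzinc alkoxide 25 (not isolated)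
Conditions: Et2Zn (2 equiv), toluene/THF, 0 °C → rt; then H2O
Reagents that add atoms: none
Why: Diethylzinc deprotonates the cyclopropanol (or its lactol tautomer, which reopens), and cyclopropoxide 23 releases ring strain by cleavage of a C4–CH2 bond to give the β-zincio ketone 24 with the metal on C2, either methylene leading to the same product. C2 then adds to the C1 aldehyde to give alkoxide 25; the closest known reaction types are the diethylzinc-induced opening of tertiary cyclopropanols to zinc homoenolates and the homoaldol addition of zinc and titanium homoenolates to aldehydes, used here intramolecularly. Ring A closes in the 6-exo-trig mode through a chair whose two reacting arms are the trans-diequatorial substituents on C5 and C10, which gives the trans-decalin. The only new stereocentre, C1, is controlled by divalent zinc bridging the aldehyde oxygen and the ether oxygen O9 in a six-membered chelate, possible only for the rotamer that turns the carbonyl oxygen towards O9, so that O1 ends equatorial (β) and syn to O9. The step needs transfer of the homoenolate carbon rather than of ethyl, and reaction at C2 rather than through the enolised homoenolate at C4; intramolecularity and the neopentyl, non-enolisable aldehyde secure the first, and the four-membered ring that attack through C4 would demand excludes the second. Epimerisation at C5 of the new ketone can only lead back to the more stable trans fusion, and the equatorial benzyloxy group on C6 is misaligned for β-elimination.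

Step 15
Reactants: 26 hydroxy ketone
Product: 27 1β-(tert-butyldimethylsilyloxy) ketone
Conditions: TBSOTf, 2,6-lutidine, CH2Cl2, −78 → 0 °C
Reagents that add atoms: tert-butyldimethylsilyl triflate, CC(C)(C)[Si](C)(C)OS(=O)(=O)C(F)(F)F
Why: Silylation of the hindered equatorial 1β-alcohol with a silyl triflate and a non-nucleophilic base, so that O1 cannot take part in the orthoester exchange of step 20.

Step 16
Reactants: 27 silyloxy ketone; 28 methyltriphenylphosphonium bromide
Product: 29 eudesm-4(15)-ene (exocyclic C4=C15; O1 TBS; O6 benzyl; O9 SEM)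
Conditions: 28, KOtBu, THF, 0 °C → reflux
Reagents that add atoms: methyltriphenylphosphonium bromide, C[P+](c1ccccc1)(c1ccccc1)c1ccccc1.[Br-]
Why: Wittig methylenation, in which reversible enolisation by the ylide is harmless because the trans fusion at C5 is the thermodynamic one and the equatorial C6–O bond lies close to the nodal plane of the C4–C5 enolate, which disfavours β-elimination.

Step 17
Reactants: 29 exocyclic alkene
Product: 30 4α,15-diol (O4 α equatorial; C15 β axial)
Conditions: OsO4 (5 mol %), N-methylmorpholine N-oxide, acetone/H2O, rt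
Reagents that add atoms: N-methylmorpholine N-oxide, C[N+]1([O-])CCOCC1; water, O
Why: Upjohn dihydroxylation, in which the β face of the exocyclic alkene is blocked by the syn-axial C14 methyl group so that osmylation from the α face places O4 α and C15 β and thereby sets the quaternary C4.

Step 18
Reactants: 30 diol benzyl ether
Product: 31 4α,6α,15-triol (O1 TBS; O9 SEM)
Conditions: H2 (1 atm), Pd(OH)2/C, EtOAc, rt
Reagents that add atoms: none
Why: Hydrogenolysis of the benzyl ether at a stage where the molecule holds no alkene, the silyl and SEM ethers being inert.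

Step 19
Reactants: 32 (E)-cinnamonitrile
Product: 34 trimethyl orthocinnamate, via methyl cinnamimidate hydrochloride 33 (not isolated)
Conditions: HCl (g), MeOH (1.1 equiv), Et2O, 0 °C; MeOH (excess), hexane, rt
Reagents that add atoms: methanol, CO
Why: Pinner reaction followed by alcoholysis of the imidate salt, the classical way from a nitrile to an orthoester, with the β-phenyl group holding back conjugate addition.

Step 20
Reactants: 31 triol; 34 trimethyl orthocinnamate
Product: 35 4,6,15-orthocinnamate with O1 TBS and O9 SEM
Conditions: 34 (1.2 equiv), pyridinium p-toluenesulfonate (10 mol %), 4 Å MS, CH2Cl2, rt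
Reagents that add atoms: trimethyl orthocinnamate, COC(OC)(OC)/C=C/c1ccccc1
Why: Acid-catalysed orthoester exchange, in which O15, O4 and O6 replace the three methoxy groups in turn, uptake of methanol by the sieves drives closure of the 2,7,8-trioxabicyclo[3.2.1]octane cage, and the cage dictates the configuration of the orthoester carbon.

Step 21
Reactants: 35 protected orthoester
Product: 36 target CNP0252898.1 (1β,9β-dihydroxyeudesmane 4α,6α,15-orthocinnamate)
Conditions: Bu4NF (excess), 4 Å MS, THF/DMPU, 60 °C
Reagents that add atoms: none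
Why: Fluoride-induced cleavage of the silyl ether and of the SEM group (loss of ethene, then of formaldehyde) under basic conditions, to which the orthoester and the styryl group are inert.

Compound list
1 | (S)-(+)-carvone | C=C(C)[C@@H]1CC(=O)C(C)=CC1 | starting material
2 | vinylmagnesium bromide | C=C[Mg]Br | starting material
3 | 2-methyl-5-isopropenyl-3-vinylcyclohexanone (vinyl β on C5, isopropenyl α on C7, C10 epimers) | C=C(C)[C@@H]1CC(=O)C(C)[C@@H](C=C)C1 | intermediate
4 | 3-isopropyl-6-methyl-5-vinylcyclohex-2-enone (vinyl β on C5, C10 epimers) | CC(C)C1=CC(=O)C(C)[C@@H](C=C)C1 | intermediate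
5 | formaldehyde | C=O | starting material
6 | lithium cross-conjugated dienolate of 4 (not isolated) | CC(C)C1=CC([O-])=C(C)[C@@H](C=C)C1.[Li+] | intermediate
7 | 6-(hydroxymethyl)-3-isopropyl-6-methyl-5-vinylcyclohex-2-enone (CH2OH α, methyl β, vinyl β) | CC(C)C1=CC(=O)[C@@](CO)(C)[C@@H](C=C)C1 | intermediate
8 | secondary ozonide of 7 (1,2,4-trioxolane at C4, not isolated) | CC(C)C1=CC(=O)[C@@](CO)(C)[C@@H](C2OCOO2)C1 | intermediate
9 | hydroxy aldehyde (C4 formyl β on C5, CH2OH α on C10, not isolated) | CC(C)C1=CC(=O)[C@@](CO)(C)[C@@H](C=O)C1 | intermediate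
10 | trans-fused lactol enone (both C4 epimers) | CC(C)C1=CC(=O)[C@]2(C)COC(O)[C@H]2C1 | intermediate
11 | trans-fused γ-lactone enone | CC(C)C1=CC(=O)[C@]2(C)COC(=O)[C@H]2C1 | intermediate
12 | TBS dienol ether of 11 (C9=C8, C7=C6) | CC(C)C1=C[C@@H]2C(=O)OC[C@@]2(C)C(O[Si](C)(C)C(C)(C)C)=C1 | intermediate
13 | 6α,9α-endoperoxide (9β-OTBS, not isolated) | CC(C)C1=C[C@]2(O[Si](C)(C)C(C)(C)C)OO[C@H]1[C@@H]3C(=O)OC[C@@]23C | intermediate
14 | 6α-hydroxy enone lactone | CC(C)C1=CC(=O)[C@]2(C)COC(=O)[C@H]2[C@@H]1O | intermediate
15 | 6α-hydroxy-7β-isopropyl-9-keto lactone | CC(C)[C@H]1CC(=O)[C@]2(C)COC(=O)[C@H]2[C@@H]1O | intermediate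
16 | 6α-benzyloxy-9-keto lactone | CC(C)[C@H]1CC(=O)[C@]2(C)COC(=O)[C@H]2[C@@H]1OCc3ccccc3 | intermediate
17 | 6α-benzyloxy-9β-hydroxy lactone | CC(C)[C@H]1C[C@@H](O)[C@]2(C)COC(=O)[C@H]2[C@@H]1OCc3ccccc3 | intermediate
18 | 6α-benzyloxy-9β-SEM-oxy lactone | CC(C)[C@H]1C[C@@H](OCOCC[Si](C)(C)C)[C@]2(C)COC(=O)[C@H]2[C@@H]1OCc3ccccc3 | intermediate
19 | ethylmagnesium bromide | CC[Mg]Br | starting material
20 | cyclopropanol diol (C1H2OH on C10, 1-hydroxycyclopropyl on C5) | CC(C)[C@H]1C[C@@H](OCOCC[Si](C)(C)C)[C@@](CO)(C)[C@@H](C2(O)CC2)[C@@H]1OCc3ccccc3 | intermediate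
21 | alkoxysulfonium chloride of 20 at O1 (not isolated) | CC(C)[C@H]1C[C@@H](OCOCC[Si](C)(C)C)[C@@](CO[S+](C)C)(C)[C@@H](C2(O)CC2)[C@@H]1OCc3ccccc3.[Cl-] | intermediate
22 | ring B aldehyde with the C5 1-hydroxycyclopropyl group (key-step precursor) | CC(C)[C@H]1C[C@@H](OCOCC[Si](C)(C)C)[C@@](C=O)(C)[C@@H](C2(O)CC2)[C@@H]1OCc3ccccc3 | intermediate
23 | ethylzinc cyclopropoxide of 22 (not isolated) | CC(C)[C@H]1C[C@@H](OCOCC[Si](C)(C)C)[C@@](C=O)(C)[C@@H](C2(O[Zn]CC)CC2)[C@@H]1OCc3ccccc3 | intermediate
24 | zinc homoenolate (C4 ketone, C2–Zn–Et, not isolated) | CC(C)[C@H]1C[C@@H](OCOCC[Si](C)(C)C)[C@@](C=O)(C)[C@@H](C(=O)CC[Zn]CC)[C@@H]1OCc3ccccc3 | intermediate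
25 | ethylzinc 1β-alkoxide of 26 (not isolated) | CC(C)[C@H]1C[C@@H](OCOCC[Si](C)(C)C)[C@@]2(C)[C@H]([C@@H]1OCc3ccccc3)C(=O)CC[C@@H]2O[Zn]CC | intermediate
26 | 1β-hydroxy-15-nor-eudesman-4-one, 6-O-benzyl 9-O-SEM ether (key-step product) | CC(C)[C@H]1C[C@@H](OCOCC[Si](C)(C)C)[C@@]2(C)[C@H]([C@@H]1OCc3ccccc3)C(=O)CC[C@@H]2O | intermediate
27 | 1-O-TBS ether of 26 | CC(C)[C@H]1C[C@@H](OCOCC[Si](C)(C)C)[C@@]2(C)[C@H]([C@@H]1OCc3ccccc3)C(=O)CC[C@@H]2O[Si](C)(C)C(C)(C)C | intermediate
28 | methyltriphenylphosphonium bromide | C[P+](c1ccccc1)(c1ccccc1)c1ccccc1.[Br-] | starting material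
29 | protected eudesm-4(15)-ene | CC(C)[C@H]1C[C@@H](OCOCC[Si](C)(C)C)[C@@]2(C)[C@H]([C@@H]1OCc3ccccc3)C(=C)CC[C@@H]2O[Si](C)(C)C(C)(C)C | intermediate
30 | 4α,15-diol, 6-O-benzyl | CC(C)[C@H]1C[C@@H](OCOCC[Si](C)(C)C)[C@@]2(C)[C@H]([C@@H]1OCc3ccccc3)[C@](O)(CO)CC[C@@H]2O[Si](C)(C)C(C)(C)C | intermediate
31 | 4α,6α,15-triol (O1 TBS, O9 SEM) | CC(C)[C@H]1C[C@@H](OCOCC[Si](C)(C)C)[C@@]2(C)[C@H]([C@@H]1O)[C@](O)(CO)CC[C@@H]2O[Si](C)(C)C(C)(C)C | intermediate
32 | (E)-cinnamonitrile | N#C/C=C/c1ccccc1 | starting material
33 | methyl (E)-cinnamimidate hydrochloride (not isolated) | COC(=N)/C=C/c1ccccc1.Cl | intermediate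
34 | trimethyl (E)-orthocinnamate | COC(OC)(OC)/C=C/c1ccccc1 | intermediate
35 | 4,6,15-orthocinnamate, O1 TBS, O9 SEM | CC(C)[C@H]1C[C@@H](OCOCC[Si](C)(C)C)[C@@]2(C)[C@@H]3[C@@H]1O[C@]1(/C=C/c4ccccc4)OC[C@@]3(CC[C@@H]2O[Si](C)(C)C(C)(C)C)O1 | intermediate
36 | CNP0252898.1 | CC(C)[C@H]1C[C@@H](O)[C@@]2(C)[C@@H]3[C@@H]1O[C@]1(/C=C/c4ccccc4)OC[C@@]3(CC[C@@H]2O)O1 | target

Total step count: 21. Longest linear sequence: 20 steps (steps 1–18, 20 and 21; step 19 is the side branch to 34).

Steps most likely to fail

Step 14. The zinc cyclopropoxide may open too slowly, or the alkylzinc carbon may be too weak a nucleophile. Protonation to the ethyl ketone on work-up, ethyl transfer to the aldehyde, or loss of chelation with poor facial selectivity at C1 would then take over. The fallback sets out from 20 and comes back at 26. It replaces the basic metal homoenolate by Lewis-acid activation of the electrophile.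
- Both hydroxyl groups of 20 are silylated (TESOTf, 2,6-lutidine) to the bis(triethylsilyl) ether F1.
- Swern conditions oxidise the primary triethylsilyl ether directly to the aldehyde and leave the tertiary cyclopropyl silyl ether, which gives the siloxycyclopropane aldehyde F2.
- TiCl4 in CH2Cl2 at −78 °C chelates the aldehyde oxygen and O9.
- The donor-substituted cyclopropane bond C4–C2 then attacks the activated carbonyl carbon with loss of the silyl group. This is a homo-Mukaiyama aldol of a cyclopropyl silyl ether, a known way to close carbocycles, and it gives 26 after aqueous work-up.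

Step 7. An ene reaction of singlet oxygen, silyl migration within the endoperoxide, or attack on the β face may divert the oxygenation. The step also inherits any wrong-site deprotonation from step 6. The fallback sets out from 11 and comes back at 18. It brings in O6 by hydroboration instead of oxygenating a dienol ether.
- Isopropenyl acetate with p-TsOH gives the dienol acetate F3.
- NaBH4 in aqueous ethanol cleaves the acetate, and the dienolate is protonated at C8.
- The β,γ-unsaturated ketone is reduced in situ from the α face to the homoallylic 9β-alcohol F4. This is the classical enone-to-homoallylic-alcohol sequence of steroid chemistry.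
- SEMCl and iPr2NEt give the SEM ether F5.
- BH3·SMe2 at 0 °C and then NaBO3 add boron to C6 and hydrogen to C7 in a syn fashion, from the α face away from the axial C14 methyl group. This gives the 6α-alcohol F6, which already has the 7β-isopropyl group.
- Benzylation as in step 9 leads to 18.

Step 12. Enolisation of the hindered lactone by the Grignard reagent (with epimerisation at C5) or plain ethyl addition may outrun the titanium-mediated cyclopropanation. The fallback sets out from 18 and comes back at 20. It builds the cyclopropanol from an enol ether.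
- MeLi (1 equiv, −78 °C) opens the lactone to the hydroxy methyl ketone F7.
- LiN(iPr)2 and excess TMSCl give the kinetic enol silane on the methyl side and silylate O1, forming the bis(trimethylsilyl) compound F8.
- Simmons–Smith cyclopropanation in the Furukawa variant (Et2Zn, CH2I2) gives the siloxycyclopropane F9.
- K2CO3 in MeOH removes both silyl groups to give 20.

Further compounds
F1 | step 14 | bis(triethylsilyl) ether of 20 | CC(C)[C@H]1C[C@@H](OCOCC[Si](C)(C)C)[C@@](CO[Si](CC)(CC)CC)(C)[C@@H](C2(O[Si](CC)(CC)CC)CC2)[C@@H]1OCc3ccccc3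
F2 | step 14 | siloxycyclopropane aldehyde (O4 triethylsilyl ether of 22) | CC(C)[C@H]1C[C@@H](OCOCC[Si](C)(C)C)[C@@](C=O)(C)[C@@H](C2(O[Si](CC)(CC)CC)CC2)[C@@H]1OCc3ccccc3
F3 | step 7 | dienol acetate of 11 | CC(C)C1=C[C@@H]2C(=O)OC[C@@]2(C)C(OC(C)=O)=C1
F4 | step 7 | homoallylic 9β-alcohol (C6=C7) | CC(C)C1=C[C@@H]2C(=O)OC[C@@]2(C)[C@H](O)C1
F5 | step 7 | SEM ether of F4 | CC(C)C1=C[C@@H]2C(=O)OC[C@@]2(C)[C@H](OCOCC[Si](C)(C)C)C1
F6 | step 7 | 6α-alcohol with 7β-isopropyl and 9β-SEM-oxy groups | CC(C)[C@H]1C[C@@H](OCOCC[Si](C)(C)C)[C@]2(C)COC(=O)[C@H]2[C@@H]1O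
F7 | step 12 | hydroxy methyl ketone (acetyl on C5) | CC(C)[C@H]1C[C@@H](OCOCC[Si](C)(C)C)[C@@](CO)(C)[C@@H](C(C)=O)[C@@H]1OCc3ccccc3
F8 | step 12 | bis(trimethylsilyl) compound (enol silane and O1 silyl ether) | CC(C)[C@H]1C[C@@H](OCOCC[Si](C)(C)C)[C@@](CO[Si](C)(C)C)(C)[C@@H](C(=C)O[Si](C)(C)C)[C@@H]1OCc3ccccc3
F9 | step 12 | siloxycyclopropane (bis(trimethylsilyl) ether of 20) | CC(C)[C@H]1C[C@@H](OCOCC[Si](C)(C)C)[C@@](CO[Si](C)(C)C)(C)[C@@H](C2(O[Si](C)(C)C)CC2)[C@@H]1OCc3ccccc3
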